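**Retrosynthetic overview** (ring atoms of the quinone: C-1 = carbonyl between C–OH and C–nonadecyl, C-2 = C–OH, C-3 = C–CH3, C-4 = second carbonyl, C-5 = CH, C-6 = C–nonadecyl)
1. Capiquinone C ⇐ two-electron oxidation of 3-methyl-6-nonadecylbenzene-1,2,4-triol, the aromatic tautomer of the cyclohexane-1,2,4-trione; the C-1 carbonyl is carried as a spiro-1,3-dithiane.
2. Masked trione ⇐ Dieckmann closure of the C-2–C-3 bond of an acyclic δ-keto ester.
3. Key disconnection C-1–C-6: the anion of ethyl 1,3-dithiane-2-carboxylate (a glyoxylate acyl-anion equivalent) adds to the β-carbon of (E)-tetracos-4-en-3-one, joining two natively electrophilic carbons by polarity reversal.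
4. Enone ⇐ icosanal + diethyl (2-oxobutyl)phosphonate (Horner–Wadsworth–Emmons); icosanal ⇐ icosan-1-ol.
5. Ring order: the six-membered carbocycle is the only ring made (step 2, de novo); the dithiane ring is bought and excised in the last step.

Assumption: the target has no stereocentre and no stereogenic double bond, so it is achiral and the single constitution drawn (side chain read as n-nonadecyl) is the whole stereochemical requirement.

**Step 1**
Reactants: 1 icosan-1-ol; 2 diethyl (2-oxobutyl)phosphonate
Product: 4 (E)-tetracos-4-en-3-one, via icosanal 3 (not isolated)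
Conditions: TEMPO (10 mol%), PhI(OAc)2 (1.05 eq), CH2Cl2, rt, 3 h; then 2 (1.2 eq), LiCl (1.3 eq), DBU (3.5 eq), MeCN, 0 °C → rt
Reagents that add atoms: none
Why: Anhydrous TEMPO/PhI(OAc)2 (oxoammonium) oxidation stops at the aldehyde, and the Masamune–Roush Horner–Wadsworth–Emmons olefination of the β-keto phosphonate in the same flask gives the (E)-enone (tandem oxidation–olefination); no stereocentre is formed.

**Step 2**
Reactants: 4 (E)-tetracos-4-en-3-one; 5 ethyl 1,3-dithiane-2-carboxylate
Product: 7 racemic 8-methyl-11-nonadecyl-1,5-dithiaspiro[5.5]undecane-7,9-dione, via Michael adduct keto ester 6 (not isolated)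
Conditions: 5 (1.1 eq), KOt-Bu (1.1 eq), THF, 0 °C, 20 min; add 4, 0 °C → rt, 2 h; then KOt-Bu (1.2 eq), t-BuOH (2 eq), 50 °C, 3 h; 1 M HCl work-up
Reagents that add atoms: none
Why: Proposed new method: the potassium enolate of 5 (a glyoxylate acyl-anion equivalent) adds reversibly 1,4 to enone 4 to forge the C-1–C-6 bond (adduct 6), proton transfer moves the ketone enolate to the ethyl side, and Dieckmann (intramolecular Claisen) attack on the ester closes the six-membered ring irreversibly as the stabilised 2-methyl-1,3-diketonate (the other enolate could only close a four-membered ring); the closest known reactions are the Michael–Claisen annulation of α,α-disubstituted ester enolates with enones to cyclohexane-1,3-diones and the conjugate addition of metallated 2-alkoxycarbonyl-1,3-dithianes to enones; the methyl-bearing and nonadecyl-bearing stereocentres form without control (racemic, partly enolised) and are erased in step 3.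

**Step 3**
Reactants: 7 racemic 8-methyl-11-nonadecyl-1,5-dithiaspiro[5.5]undecane-7,9-dione
Product: 10 capiquinone C (2-hydroxy-3-methyl-6-nonadecyl-1,4-benzoquinone), via 3-methyl-6-nonadecylcyclohexane-1,2,4-trione 8 (not isolated), via 3-methyl-6-nonadecylbenzene-1,2,4-triol 9 (not isolated)
Conditions: PhI(OCOCF3)2 (3.0 eq), MeCN/THF/H2O (5:4:1), 0 °C → rt, 1 h
Reagents that add atoms: water, O
Why: Oxidative dethioketalisation by trivalent iodine (S-activation, hydrolysis, water supplying the C-1 oxygen) frees trione 8, which tautomerises to the aromatic triol 9 and is oxidised by a second equivalent of PhI(OCOCF3)2 (hydroquinone-to-quinone oxidation) to the para-quinone that keeps the C-2 hydroxyl; no stereocentre remains.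

**Compound list**
1 | icosan-1-ol | CCCCCCCCCCCCCCCCCCCCO | starting material
2 | diethyl (2-oxobutyl)phosphonate | CCC(=O)CP(=O)(OCC)OCC | starting material
3 | icosanal (formed in the flask in step 1) | CCCCCCCCCCCCCCCCCCCC=O | intermediate
4 | (E)-tetracos-4-en-3-one | CCCCCCCCCCCCCCCCCCC/C=C/C(=O)CC | intermediate
5 | ethyl 1,3-dithiane-2-carboxylate | CCOC(=O)C1SCCCS1 | starting material
6 | ethyl 2-(3-oxotetracosan-5-yl)-1,3-dithiane-2-carboxylate (racemic; formed in the flask in step 2) | CCCCCCCCCCCCCCCCCCCC(CC(=O)CC)C1(SCCCS1)C(=O)OCC | intermediate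
7 | 8-methyl-11-nonadecyl-1,5-dithiaspiro[5.5]undecane-7,9-dione (racemic, diastereomer/enol mixture) | CCCCCCCCCCCCCCCCCCCC1CC(=O)C(C)C(=O)C12SCCCS2 | intermediate
8 | 3-methyl-6-nonadecylcyclohexane-1,2,4-trione (racemic; formed in the flask in step 3) | CCCCCCCCCCCCCCCCCCCC1CC(=O)C(C)C(=O)C1=O | intermediate
9 | 3-methyl-6-nonadecylbenzene-1,2,4-triol (formed in the flask in step 3) | CCCCCCCCCCCCCCCCCCCc1cc(O)c(C)c(O)c1O | intermediate
10 | capiquinone C, 2-hydroxy-3-methyl-6-nonadecyl-1,4-benzoquinone (achiral) | CCCCCCCCCCCCCCCCCCCC1=CC(=O)C(C)=C(O)C1=O | target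

**Totals**
Total step count: 3. Longest linear sequence: 3 (1 → 4 → 7 → 10).

**Steps most likely to fail, with fallbacks**

Step 2 (highest risk). The hindered tertiary carbanion may add reversibly or sluggishly to the β-alkyl enone, the enone may self-condense under base, and the ester to be attacked sits on a quaternary carbon. The fallback sets out from 5 and comes back to the route at 6, which is then closed to 7. Compound 5 is converted with LiN(i-Pr)2 and Me3SiCl in THF at −78 °C into the silyl ketene acetal 2-[ethoxy(trimethylsilyloxy)methylidene]-1,3-dithiane F2. A TiCl4-promoted Mukaiyama–Michael addition of F2 to enone 4 in CH2Cl2 at −78 °C, followed by aqueous work-up, gives the keto ester 6 as an isolated compound. A separate Dieckmann closure with KOt-Bu in THF/t-BuOH then gives 7. This replaces the reversible anionic addition by an irreversible Lewis-acid-driven one and decouples the two bond formations.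

Step 3. Trivalent iodine may oxygenate the enolised 1,3-dione carbon before the sulfur is removed, or sulfur fragments may add to the quinone. The fallback sets out from 7 and comes back at 10. Desulfurisation with Raney Ni (W-2) in EtOH/THF at reflux gives 2-methyl-5-nonadecylcyclohexane-1,3-dione F3. Dehydrogenation over Pd/C in refluxing p-cymene gives 2-methyl-5-nonadecylbenzene-1,3-diol F4. Teuber oxidation with (KSO3)2NO in aqueous KH2PO4/acetone then attacks the only free position para to a hydroxyl and gives 10. Here the C-1 oxygen is reintroduced by phenol oxidation instead of being unveiled from the dithiane, and the dithiane serves as a traceless activating group for the same key C–C bond.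

Step 1. Residual PhI(OAc)2 and acetic acid may intercept the phosphonate anion, and the waxy alcohol is poorly soluble. The fallback sets out from 1 and comes back at 4. Swern oxidation ((COCl)2, DMSO, Et3N, CH2Cl2, −78 °C) gives isolated icosanal 3. Wittig methylenation with Ph3P=CH2 (from Ph3PCH3Br and KOt-Bu, THF) gives henicos-1-ene F1. Cross-metathesis with pent-1-en-3-one (3 eq) and the second-generation Grubbs catalyst RuCl2(=CHPh)(H2IMes)(PCy3) (3 mol%) in CH2Cl2 at 40 °C gives the (E)-enone 4, replacing carbonyl olefination by olefin metathesis.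

**Further compounds**
F1 | step 1 | henicos-1-ene | CCCCCCCCCCCCCCCCCCCC=C
F2 | step 2 | 2-[ethoxy(trimethylsilyloxy)methylidene]-1,3-dithiane | CCOC(O[Si](C)(C)C)=C1SCCCS1
F3 | step 3 | 2-methyl-5-nonadecylcyclohexane-1,3-dione | CCCCCCCCCCCCCCCCCCCC1CC(=O)C(C)C(=O)C1
F4 | step 3 | 2-methyl-5-nonadecylbenzene-1,3-diol | CCCCCCCCCCCCCCCCCCCc1cc(O)c(C)c(O)c1
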